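**Retrosynthetic overview**

1. Target 20 ⇐ transannular crossed [2+2] photocycloaddition of the eleven-membered cross-conjugated trienone 19. It forms C4–C10 and C5–C11, so ring A (cyclohexenone), the cyclobutane and the cycloheptane all close in this one step.
2. 19 ⇐ Nozaki–Hiyama–Kishi macrocyclisation (C9–C10, sets C9) of iodo-trienone aldehyde 18 ⇐ Heck coupling (C3–C4) of alkene 10 with the symmetric diiodide 16.
3. 10 ⇐ methyl (S)-glycerate acetonide 1 (C8 bought; C6 by reverse prenylation; C7 by Felkin–Anh reduction) and two angelic acid units.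
4. 16 ⇐ two prop-1-ynylmagnesium bromide units and ethyl formate.
5. Ring order: the eleven-membered carbocycle first, then the four-, six- and seven-membered rings together.

Assumption: carbons are numbered as in longipinane (C1 ketone, C2=C3 enone, C4 and C11 bridgeheads, C5 and C10 one-carbon bridges, C6 = CMe2, C7–C9 oxygenated); alkene geometry in 17–19 is written as formed and is equilibrated in step 13; in the iridium sensitiser, dF(CF3)ppy is cyclometalated 2-(2,4-difluorophenyl)-5-(trifluoromethyl)pyridine and dtbbpy is 4,4'-di-tert-butyl-2,2'-bipyridine.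

**Route**

Step 1
Reactants: 1 methyl (S)-2,2-dimethyl-1,3-dioxolane-4-carboxylate
Product: 2 (S)-N-methoxy-N,2,2-trimethyl-1,3-dioxolane-4-carboxamide
Conditions: MeNH(OMe)·HCl, i-PrMgCl, THF, −20 °C
Reagents that add atoms: N,O-dimethylhydroxylamine hydrochloride, CNOC.Cl
Why: Weinreb amide formation by aminolysis of the ester with the magnesium amide at low temperature, which leaves the C8 stereocentre untouched.

Step 2
Reactants: 2 (S)-N-methoxy-N,2,2-trimethyl-1,3-dioxolane-4-carboxamide; 3 prenylmagnesium chloride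
Product: 4 1-[(4S)-2,2-dimethyl-1,3-dioxolan-4-yl]-2,2-dimethylbut-3-en-1-one
Conditions: THF, −78 → 0 °C; aq. NH4Cl
Reagents that add atoms: none
Why: Weinreb ketone synthesis with γ-selective (SE2′, reverse prenyl) attack of the allylic Grignard reagent builds the C6 quaternary carbon, and the chelated tetrahedral intermediate stops the addition at the ketone.

Step 3
Reactants: 4 1-[(4S)-2,2-dimethyl-1,3-dioxolan-4-yl]-2,2-dimethylbut-3-en-1-one
Product: 5 (1S)-1-[(4S)-2,2-dimethyl-1,3-dioxolan-4-yl]-2,2-dimethylbut-3-en-1-ol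
Conditions: LiBH(s-Bu)3, THF, −78 °C
Reagents that add atoms: none
Why: Felkin–Anh reduction of the α-alkoxy ketone, in which the bulky hydride attacks anti to the C8–O bond and gives the syn (7S,8S) alcohol.

Step 4
Reactants: 5 (1S)-1-[(4S)-2,2-dimethyl-1,3-dioxolan-4-yl]-2,2-dimethylbut-3-en-1-ol
Product: 6 (2S,3S)-4,4-dimethylhex-5-ene-1,2,3-triol
Conditions: AcOH–H2O (4:1), 45 °C
Reagents that add atoms: none
Why: Acid-catalysed acetonide hydrolysis, which does not touch the stereocentres or the 1,1-dimethylallyl group.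

Step 5
Reactants: 6 (2S,3S)-4,4-dimethylhex-5-ene-1,2,3-triol
Product: 7 (2S,3S)-4,4-dimethyl-1-(triethylsilyloxy)hex-5-ene-2,3-diol
Conditions: Et3SiCl (1.05 equiv), imidazole, CH2Cl2, −40 °C
Reagents that add atoms: chlorotriethylsilane, CC[Si](Cl)(CC)CC
Why: Selective silylation of the primary hydroxyl over the two hindered secondary hydroxyls.

Step 6
Reactants: 7 (2S,3S)-4,4-dimethyl-1-(triethylsilyloxy)hex-5-ene-2,3-diol; 8 angelic acid
Product: 10 (2S,3S)-4,4-dimethyl-1-(triethylsilyloxy)hex-5-ene-2,3-diyl bis[(Z)-2-methylbut-2-enoate], via angelic 2,4,6-trichlorobenzoic anhydride 9 (not isolated)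
Conditions: 8 (3 equiv), 2,4,6-trichlorobenzoyl chloride (3 equiv), Et3N, toluene, 25 °C; then 7, 80 °C (no DMAP)
Reagents that add atoms: angelic acid (second equivalent of 8), C/C=C(/C)C(=O)O; 2,4,6-trichlorobenzoyl chloride, O=C(Cl)c1c(Cl)cc(Cl)cc1Cl (its atoms stay in 9)
Why: Yamaguchi esterification through the mixed anhydride without a nucleophilic catalyst, which acylates both secondary hydroxyls while avoiding isomerisation of the angelate to the tiglate.

Step 7
Reactants: 11 prop-1-ynylmagnesium bromide; 12 ethyl formate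
Product: 14 hepta-2,5-diyn-4-ol, via but-2-ynal 13 (not isolated)
Conditions: 11 (2.2 equiv in all), THF, 0 → 25 °C; aq. NH4Cl
Reagents that add atoms: prop-1-ynylmagnesium bromide (second equivalent of 11), CC#C[Mg]Br
Why: Double Grignard addition to a formate ester, in which the first equivalent of 11 gives but-2-ynal in the flask and the second equivalent adds to that aldehyde to give the symmetric carbinol.

Step 8
Reactants: 14 hepta-2,5-diyn-4-ol
Product: 15 hepta-2,5-diyn-4-one
Conditions: MnO2, CH2Cl2, 25 °C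
Reagents that add atoms: none
Why: MnO2 oxidation of an activated (doubly propargylic) alcohol.

Step 9
Reactants: 15 hepta-2,5-diyn-4-one
Product: 16 (2Z,5Z)-2,6-diiodohepta-2,5-dien-4-one
Conditions: NaI (2.5 equiv), AcOH, 25 °C
Reagents that add atoms: sodium iodide (one iodide per arm), [Na+].[I-]
Why: Twofold conjugate hydroiodination of the ynone (iodide addition, then protonation anti) gives the Z β-iodo enone on both arms.

Step 10
Reactants: 10 (2S,3S)-4,4-dimethyl-1-(triethylsilyloxy)hex-5-ene-2,3-diyl bis[(Z)-2-methylbut-2-enoate]; 16 (2Z,5Z)-2,6-diiodohepta-2,5-dien-4-one (3 equiv)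
Product: 17 (2S,3S,5E,7Z,10Z)-11-iodo-4,4,7-trimethyl-9-oxo-1-(triethylsilyloxy)dodeca-5,7,10-triene-2,3-diyl bis[(Z)-2-methylbut-2-enoate]
Conditions: Pd(OAc)2 (10 mol %), Ag2CO3, DMF, 50 °C
Reagents that add atoms: none
Why: Mizoroki–Heck coupling with retention at the vinyl iodide; insertion occurs at the terminal alkene carbon and β-hydride elimination can only go toward C4 because C6 is quaternary, which gives the E diene, and the excess of 16 limits double coupling.

Step 11
Reactants: 17 (2S,3S,5E,7Z,10Z)-11-iodo-4,4,7-trimethyl-9-oxo-1-(triethylsilyloxy)dodeca-5,7,10-triene-2,3-diyl bis[(Z)-2-methylbut-2-enoate]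
Product: 18 (2R,3S,5E,7Z,10Z)-11-iodo-4,4,7-trimethyl-1,9-dioxododeca-5,7,10-triene-2,3-diyl bis[(Z)-2-methylbut-2-enoate]
Conditions: (COCl)2, DMSO, CH2Cl2, −78 °C; then i-Pr2NEt, −78 → −30 °C
Reagents that add atoms: none
Why: Swern oxidation applied directly to the primary triethylsilyl ether (oxidative desilylation) gives the aldehyde in one operation; the C8 descriptor changes only because of ligand priorities.

Step 12
Reactants: 18 (2R,3S,5E,7Z,10Z)-11-iodo-4,4,7-trimethyl-1,9-dioxododeca-5,7,10-triene-2,3-diyl bis[(Z)-2-methylbut-2-enoate]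
Product: 19 (2Z,4E,7S,8S,9S,10Z)-9-hydroxy-3,6,6,10-tetramethyl-1-oxocycloundeca-2,4,10-triene-7,8-diyl bis[(Z)-2-methylbut-2-enoate]
Conditions: CrCl2 (8 equiv), NiCl2 (2 mol %), DMSO–THF (1:3), 2 mM, 25 °C, slow addition
Reagents that add atoms: none
Why: Intramolecular Nozaki–Hiyama–Kishi coupling, chemoselective for the aldehyde over the ketone and esters, in which the vinylchromium adds anti to the C8–O bond (Felkin–Anh) and sets the 8,9-anti (9S) carbinol.

Step 13
Reactants: 19 (2Z,4E,7S,8S,9S,10Z)-9-hydroxy-3,6,6,10-tetramethyl-1-oxocycloundeca-2,4,10-triene-7,8-diyl bis[(Z)-2-methylbut-2-enoate]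
Product: 20 (4R,5S,7S,8S,9S,10R,11R)-9-hydroxy-1-oxolongipin-2-ene-7,8-diyl bis[(Z)-2-methylbut-2-enoate] (7β,8α-diangeloyloxy-9α-hydroxylongipin-2-en-1-one)
Conditions: [Ir(dF(CF3)ppy)2(dtbbpy)]PF6 (1 mol %), degassed MeCN (2 mM), 450 nm LEDs, 25 °C
Reagents that add atoms: none
Why: Proposed new method: triplet energy transfer from the excited iridium sensitiser (about 61 kcal/mol) reaches only the cross-conjugated dienone (about 55–58 kcal/mol; the angelates, above 72 kcal/mol, are not sensitised and keep their Z geometry), the ring alkenes equilibrate, and the dienone triplet attacks through C4 the β-carbon C10 of the enone in the 6-endo mode (closing ring A and the seven-membered ring and leaving an α-keto radical at C11 and a secondary radical at C5), after which the 1,4-biradical collapses to the C5–C11 bond; the parallel 1,5-closure is disfavoured because it would bond C4 to the enone α-carbon and then have to join the two most hindered centres C5 and C10; C10 is attacked anti to the C9–O bond with the C8 chain turned away from the C10 methyl (1,2-allylic strain) and the ring then fixes C4, C5 and C11, so all four new stereocentres follow from C9; the closest known reaction type is the visible-light energy-transfer crossed intramolecular [2+2] photocycloaddition of 2-vinylaryl vinyl ketones to benzobicyclo[3.1.1]heptanones, together with transannular [2+2] photocycloadditions of medium-ring dienes.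

**Compound list**

1 | methyl (S)-2,2-dimethyl-1,3-dioxolane-4-carboxylate | COC(=O)[C@@H]1COC(C)(C)O1 | starting material
2 | (S)-N-methoxy-N,2,2-trimethyl-1,3-dioxolane-4-carboxamide | CON(C)C(=O)[C@@H]1COC(C)(C)O1 | intermediate
3 | prenylmagnesium chloride (3-methylbut-2-enylmagnesium chloride) | CC(C)=CC[Mg]Cl | starting material
4 | 1-[(4S)-2,2-dimethyl-1,3-dioxolan-4-yl]-2,2-dimethylbut-3-en-1-one | C=CC(C)(C)C(=O)[C@@H]1COC(C)(C)O1 | intermediate
5 | (1S)-1-[(4S)-2,2-dimethyl-1,3-dioxolan-4-yl]-2,2-dimethylbut-3-en-1-ol | C=CC(C)(C)[C@H](O)[C@@H]1COC(C)(C)O1 | intermediate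
6 | (2S,3S)-4,4-dimethylhex-5-ene-1,2,3-triol | C=CC(C)(C)[C@H](O)[C@@H](O)CO | intermediate
7 | (2S,3S)-4,4-dimethyl-1-(triethylsilyloxy)hex-5-ene-2,3-diol | C=CC(C)(C)[C@H](O)[C@@H](O)CO[Si](CC)(CC)CC | intermediate
8 | angelic acid, (Z)-2-methylbut-2-enoic acid | C/C=C(/C)C(=O)O | starting material
9 | angelic 2,4,6-trichlorobenzoic anhydride | C/C=C(/C)C(=O)OC(=O)c1c(Cl)cc(Cl)cc1Cl | intermediate
10 | (2S,3S)-4,4-dimethyl-1-(triethylsilyloxy)hex-5-ene-2,3-diyl bis[(Z)-2-methylbut-2-enoate] | C/C=C(/C)C(=O)O[C@@H](CO[Si](CC)(CC)CC)[C@@H](OC(=O)/C(C)=C\C)C(C)(C)C=C | intermediate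
11 | prop-1-ynylmagnesium bromide | CC#C[Mg]Br | starting material
12 | ethyl formate | CCOC=O | starting material
13 | but-2-ynal | CC#CC=O | intermediate
14 | hepta-2,5-diyn-4-ol | CC#CC(O)C#CC | intermediate
15 | hepta-2,5-diyn-4-one | CC#CC(=O)C#CC | intermediate
16 | (2Z,5Z)-2,6-diiodohepta-2,5-dien-4-one | I/C(C)=C\C(=O)/C=C(C)\I | intermediate
17 | (2S,3S,5E,7Z,10Z)-11-iodo-4,4,7-trimethyl-9-oxo-1-(triethylsilyloxy)dodeca-5,7,10-triene-2,3-diyl bis[(Z)-2-methylbut-2-enoate] | C/C=C(/C)C(=O)O[C@@H](CO[Si](CC)(CC)CC)[C@@H](OC(=O)/C(C)=C\C)C(C)(C)/C=C/C(C)=C\C(=O)/C=C(C)\I | intermediate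
18 | (2R,3S,5E,7Z,10Z)-11-iodo-4,4,7-trimethyl-1,9-dioxododeca-5,7,10-triene-2,3-diyl bis[(Z)-2-methylbut-2-enoate] | C/C=C(/C)C(=O)O[C@@H](C=O)[C@@H](OC(=O)/C(C)=C\C)C(C)(C)/C=C/C(C)=C\C(=O)/C=C(C)\I | intermediate
19 | (2Z,4E,7S,8S,9S,10Z)-9-hydroxy-3,6,6,10-tetramethyl-1-oxocycloundeca-2,4,10-triene-7,8-diyl bis[(Z)-2-methylbut-2-enoate] | C/C=C(/C)C(=O)O[C@@H]1[C@@H](OC(=O)/C(C)=C\C)C(C)(C)/C=C/C(C)=C\C(=O)/C=C(C)\[C@@H]1O | intermediate
20 | (4R,5S,7S,8S,9S,10R,11R)-9-hydroxy-1-oxolongipin-2-ene-7,8-diyl bis[(Z)-2-methylbut-2-enoate] | C/C=C(/C)C(=O)O[C@@H]1[C@@H](OC(=O)/C(C)=C\C)C(C)(C)[C@@H]2[C@H]3C(=O)C=C(C)[C@@H]2[C@@]3(C)[C@@H]1O | target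

**Step count**

Total step count: 13. Longest linear sequence: 10 steps (steps 1–6 and 10–13); steps 7–9 make the diiodide 16 in a side branch.

**Steps most likely to fail, with fallbacks**

Step 12 (strained eleven-membered ring; C9 selectivity). The fallback sets out from 10 and comes back at 19, closing the ring at C3–C4 instead of C9–C10. Silyl ether 10 is oxidised directly under the conditions of step 11 to the aldehyde (2R,3S)-4,4-dimethyl-1-oxohex-5-ene-2,3-diyl bis[(Z)-2-methylbut-2-enoate] F1. F1 is then coupled intermolecularly with an excess of 16 (CrCl2, NiCl2 cat., DMSO) to give the open-chain alcohol (4S,5S,6S,7Z,10Z)-6-hydroxy-11-iodo-3,3,7-trimethyl-9-oxododeca-1,7,10-triene-4,5-diyl bis[(Z)-2-methylbut-2-enoate] F2. An intramolecular Heck reaction of F2 (Pd(OAc)2, Ag2CO3, MeCN, high dilution) returns 19.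

Step 13 (the proposed new photocycloaddition; parallel closure or mere isomerisation may win). The fallback uses known reaction types only, sets out from 10 (through aldehyde F1, made as above) and comes back at 20. Commercial (Z)-3-iodobut-2-enoic acid is converted (carbonyldiimidazole, then MeNH(OMe)·HCl) into (Z)-3-iodo-N-methoxy-N-methylbut-2-enamide F3. γ-Selective addition of but-2-enylmagnesium chloride to F3 gives (Z)-6-iodo-3-methylhepta-1,5-dien-4-one F4. Nozaki–Hiyama–Kishi coupling of F1 with F4 (CrCl2, NiCl2 cat., DMSO) gives (4S,5S,6S,7Z)-6-hydroxy-3,3,7,10-tetramethyl-9-oxododeca-1,7,11-triene-4,5-diyl bis[(Z)-2-methylbut-2-enoate] F5. Ring-closing metathesis (second-generation Hoveyda–Grubbs catalyst, toluene, 80 °C, high dilution) gives the ten-membered 1,5-dien-3-one (3E,6S,7S,8S,9Z)-8-hydroxy-2,5,5,9-tetramethyl-1-oxocyclodeca-3,9-diene-6,7-diyl bis[(Z)-2-methylbut-2-enoate] F6, which lacks C2. Direct irradiation of F6 (350 nm, benzene) is the long-established crossed enone–alkene photocycloaddition of 1,5-hexadien-3-ones, in which the normal 1,5-closure itself delivers the C4–C10 and C5–C11 bonds; it gives the 2-norlongipinan-1-one F7 (a bicyclo[2.1.1]hexan-2-one with the cage configuration of 20). The missing carbon is then inserted by an Ito–Saegusa ring expansion: the only possible enolisation (toward C3) with Me3SiOTf and Et3N gives the bis(trimethylsilyl) enol ether F8, Et2Zn and CH2I2 give the siloxycyclopropane F9, FeCl3 in DMF gives the ring-expanded β-chloro ketone F10 (3-chloro-2,3-dihydro-20), and NaOAc in MeOH eliminates HCl to give 20.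

Step 6 (double acylation of two hindered hydroxyls; risk of tiglate formation). The fallback sets out from 7 and comes back at 10, building the Z alkenes on the substrate instead of transferring them. Diol 7 is esterified with 2-[bis(2,2,2-trifluoroethoxy)phosphoryl]propanoic acid (DCC, DMAP cat., CH2Cl2) to give (2S,3S)-4,4-dimethyl-1-(triethylsilyloxy)hex-5-ene-2,3-diyl bis{2-[bis(2,2,2-trifluoroethoxy)phosphoryl]propanoate} F11. A double Still–Gennari olefination of F11 with acetaldehyde (KN(SiMe3)2, 18-crown-6, THF, −78 °C) gives 10.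

**Further compounds**

F1 | step 12 | (2R,3S)-4,4-dimethyl-1-oxohex-5-ene-2,3-diyl bis[(Z)-2-methylbut-2-enoate] | C/C=C(/C)C(=O)O[C@@H](C=O)[C@@H](OC(=O)/C(C)=C\C)C(C)(C)C=C
F2 | step 12 | (4S,5S,6S,7Z,10Z)-6-hydroxy-11-iodo-3,3,7-trimethyl-9-oxododeca-1,7,10-triene-4,5-diyl bis[(Z)-2-methylbut-2-enoate] | C/C=C(/C)C(=O)O[C@@H]([C@@H](O)\C(C)=C/C(=O)/C=C(C)\I)[C@@H](OC(=O)/C(C)=C\C)C(C)(C)C=C
F3 | step 13 | (Z)-3-iodo-N-methoxy-N-methylbut-2-enamide | CON(C)C(=O)/C=C(C)\I
F4 | step 13 | (Z)-6-iodo-3-methylhepta-1,5-dien-4-one (racemic at C3) | C=CC(C)C(=O)/C=C(C)\I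
F5 | step 13 | (4S,5S,6S,7Z)-6-hydroxy-3,3,7,10-tetramethyl-9-oxododeca-1,7,11-triene-4,5-diyl bis[(Z)-2-methylbut-2-enoate] (both C10 epimers) | C/C=C(/C)C(=O)O[C@@H]([C@@H](O)\C(C)=C/C(=O)C(C)C=C)[C@@H](OC(=O)/C(C)=C\C)C(C)(C)C=C
F6 | step 13 | (3E,6S,7S,8S,9Z)-8-hydroxy-2,5,5,9-tetramethyl-1-oxocyclodeca-3,9-diene-6,7-diyl bis[(Z)-2-methylbut-2-enoate] (both C2 epimers) | C/C=C(/C)C(=O)O[C@@H]1[C@@H](OC(=O)/C(C)=C\C)C(C)(C)/C=C/C(C)C(=O)/C=C(C)\[C@@H]1O
F7 | step 13 | 7,8-bis(angeloyloxy)-9-hydroxy-2-norlongipinan-1-one (C1 bonded directly to C3; cage configuration as in 20; both C3 epimers) | C/C=C(/C)C(=O)O[C@@H]1[C@@H](OC(=O)/C(C)=C\C)C(C)(C)[C@@H]2[C@H]3C(=O)C(C)[C@@H]2[C@@]3(C)[C@@H]1O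
F8 | step 13 | 1,9-bis(trimethylsilyloxy)-7,8-bis(angeloyloxy)-2-norlongipin-1(3)-ene (silyl enol ether of F7, C9 hydroxyl silylated) | C/C=C(/C)C(=O)O[C@@H]1[C@@H](OC(=O)/C(C)=C\C)C(C)(C)[C@@H]2[C@H]3C(O[Si](C)(C)C)=C(C)[C@@H]2[C@@]3(C)[C@@H]1O[Si](C)(C)C
F9 | step 13 | siloxycyclopropane from F8 (CH2 bridging C1 and C3) | C/C=C(/C)C(=O)O[C@@H]1[C@@H](OC(=O)/C(C)=C\C)C(C)(C)[C@@H]2[C@H]3C4(O[Si](C)(C)C)CC4(C)[C@@H]2[C@@]3(C)[C@@H]1O[Si](C)(C)C
F10 | step 13 | 3-chloro-7,8-bis(angeloyloxy)-9-hydroxylongipinan-1-one (3-chloro-2,3-dihydro-20; both C3 epimers) | C/C=C(/C)C(=O)O[C@@H]1[C@@H](OC(=O)/C(C)=C\C)C(C)(C)[C@@H]2[C@H]3C(=O)CC(C)(Cl)[C@@H]2[C@@]3(C)[C@@H]1O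
F11 | step 6 | (2S,3S)-4,4-dimethyl-1-(triethylsilyloxy)hex-5-ene-2,3-diyl bis{2-[bis(2,2,2-trifluoroethoxy)phosphoryl]propanoate} | C=CC(C)(C)[C@H](OC(=O)C(C)P(=O)(OCC(F)(F)F)OCC(F)(F)F)[C@@H](OC(=O)C(C)P(=O)(OCC(F)(F)F)OCC(F)(F)F)CO[Si](CC)(CC)CC
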